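C5 chains: each one stands ortho to a free OH (C6 beside O7 in ring A, C2' beside O3' and C5' beside O4' in ring B). One triple aromatic Claisen rearrangement of the O7-prenyl/O3',O4'-diallyl tri-ether therefore sets all three aryl–C bonds, and cross-metathesis then turns the two allyl groups into prenyl groups.
Core: ring C (the dihydropyran) is cut at C2–C3 and C4–C4a. The C3–C4 bridge enters as an acetaldehyde enol silane (C3 donor, C4 acceptor) in an enantioselective oxa-Povarov-type (4+2) annulation with an aryl oxocarbenium ion, and ionic hydrogenation removes the leftover C4 oxygen.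
Enabling feature: O1 joins benzylic C2, whose cation is stabilised by O1 and by the para oxygen O4' of ring B, to C8a of ring A, whose neighbour C4a lies ortho to O1 and para to O7. C2=O1(+)–C8a=C4a is thus a cationic 2-oxadiene with one electrophilic and one nucleophilic end, and the bridge between them carries no substituent.
Precursor and ring order: an O-aryl O-pivaloyl acetal is made from 3,4-bis(allyloxy)benzaldehyde, pivaloyl chloride and 3-(prenyloxy)phenol. Rings A and B are bought (resorcinol, 3,4-dihydroxybenzaldehyde), and ring C is the only ring formed (step 4).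

Key step: step 4

Assumption: the sense of induction of the chiral acid in step 4 must be found by experiment, so the catalyst enantiomer (both derive from commercial (R)- or (S)-BINOL) that gives the 2S series is taken; enol silane 9 is taken as purchasable (otherwise one operation from THF, n-BuLi and t-BuMe2SiCl).

Step 1
Reactants: 1 resorcinol; 2 prenyl bromide (1-bromo-3-methylbut-2-ene)
Product: 3 3-(3-methylbut-2-enyloxy)phenol
Conditions: 1 (3 equiv), K2CO3, acetone, reflux
Reagents that add atoms: none
Why: Williamson ether synthesis, in which the excess of the symmetric diphenol holds the reaction at the mono-ether and the aprotic medium favours O- over C-alkylation.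

Step 2
Reactants: 4 3,4-dihydroxybenzaldehyde; 5 allyl bromide
Product: 6 3,4-bis(allyloxy)benzaldehyde
Conditions: 5 (2.4 equiv), K2CO3, DMF, 50 °C
Reagents that add atoms: none
Why: Double Williamson ether synthesis with a primary allylic bromide, the aldehyde being inert to K2CO3.

Step 3
Reactants: 6 3,4-bis(allyloxy)benzaldehyde; 3 3-(3-methylbut-2-enyloxy)phenol
Product: 8 [3,4-bis(allyloxy)phenyl][3-(3-methylbut-2-enyloxy)phenoxy]methyl pivalate (racemic), via chloro ester 7 (not isolated)
Conditions: t-BuCOCl (1.1 equiv), ZnCl2 (5 mol %), CH2Cl2, 0 °C to rt, volatiles removed; then 3, Cs2CO3, MeCN, 0 °C; filtration through basic alumina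
Reagents that add atoms: pivaloyl chloride, CC(C)(C)C(=O)Cl
Why: ZnCl2-catalysed addition of an acyl chloride across an aldehyde C=O gives the 1-chloroalkyl ester 7, whose labile benzylic chloride is displaced by the caesium phenoxide of 3 (O-alkylation of a phenol with a 1-chloroalkyl carboxylate, the reaction type behind acyloxyalkyl aryl ethers); the bulky pivaloyl group suppresses acyl transfer, and the new centre is racemic and is erased on ionisation in step 4.

Step 4
Reactants: 8 [3,4-bis(allyloxy)phenyl][3-(3-methylbut-2-enyloxy)phenoxy]methyl pivalate; 9 tert-butyldimethyl(vinyloxy)silane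
Product: 12 (2S,4S)-2-[3,4-bis(allyloxy)phenyl]-4-(tert-butyldimethylsilyloxy)-7-(3-methylbut-2-enyloxy)chroman, via aryl oxocarbenium ion 10 (not isolated), via silyloxocarbenium ion 11 (not isolated)
Conditions: chiral imidodiphosphorimidate Brønsted acid (IDPi type: two 3,3'-diaryl-BINOL phosphorus units bridged by NH, each P=N–SO2CF3; 5 mol %), 9 (1.5 equiv, slow addition), toluene, −78 °C; Et3N quench
Reagents that add atoms: none
Why: Proposed new method: the strong chiral acid ionises the pivalate of 8 (a far better nucleofuge than the aryloxide, so only the aryl oxocarbenium ion 10 forms), the CH2 terminus of enol silane 9 adds to its cationic carbon (C2–C3 bond) inside the confined chiral anion, and the silyloxocarbenium ion 11 so formed is captured by C4a of ring A (C4–C4a bond), loss of the arene proton returning the acid. The closest known reaction types are the racemic, SnCl4-promoted oxa-Povarov reaction of aryl oxocarbenium ions with alkenes and the imidodiphosphorimidate-catalysed enantioselective additions of acetaldehyde enol silanes to aldehydes and of silyl nucleophiles to oxocarbenium ions made from lactol acetates; new is their merger into an enantioselective formal (4+2) annulation. Ring C closes by a 6-exo-trig Friedel–Crafts attack of the arene on the C4=O(+) bond, which lies outside the new ring. C2 is set in the first, irreversible C–C bond formation by the chiral counter-anion, which covers one face of the planar cation 10 (catalyst control), and C4 follows by substrate control from a chair-like closure with the aryl and siloxy groups pseudo-equatorial (2,4-cis), a centre that step 5 erases. The step needs chemoselectivity for 9 over the allyl and prenyl C=C bonds and over ring A of a second molecule, secured by the much higher nucleophilicity of the enol silane, and regioselectivity for closure at the ring A carbon para to the prenyloxy group instead of the carbon between the two oxygens, secured by para activation and the lower steric demand there. The low temperature and the bulky silyl group should keep the C4 siloxy group and the C2–O1 bond of 12 from ionising again, so that neither over-alkylation nor racemisation sets in.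

Step 5
Reactants: 12 (2S,4S)-2-[3,4-bis(allyloxy)phenyl]-4-(tert-butyldimethylsilyloxy)-7-(3-methylbut-2-enyloxy)chroman
Product: 13 (2S)-2-[3,4-bis(allyloxy)phenyl]-7-(3-methylbut-2-enyloxy)chroman
Conditions: Et3SiH (5 equiv), Et3SiOTf (10 mol %), CH2Cl2, −78 °C; Et3N quench
Reagents that add atoms: none
Why: Ionic hydrogenation of an activated benzylic silyl ether (the reaction type that takes flavan-4-ols to flavans): Et3Si(+) removes the C4 siloxy group as the disiloxane because the C4 cation is stabilised by O1 (ortho) and O7 (para), Et3SiH delivers hydride and renews Et3Si(+), and at −78 °C the far less basic aryl ether oxygen O1 is not activated, so the C2–O1 bond, the C2 configuration and the allyl and prenyl ethers should persist.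

Step 6
Reactants: 13 (2S)-2-[3,4-bis(allyloxy)phenyl]-7-(3-methylbut-2-enyloxy)chroman
Product: 14 (2S)-2-(3,4-diacetoxy-2,5-diallylphenyl)-6-(2-methylbut-3-en-2-yl)chroman-7-yl acetate
Conditions: Ac2O (12 equiv), N,N-diethylaniline, argon, sealed tube, 195 °C
Reagents that add atoms: acetic anhydride, CC(=O)OC(C)=O
Why: Three aromatic Claisen rearrangements ([3,3] shifts, each followed by rearomatisation) run in one pot: the O3' and O4' allyl groups can only reach their single free ortho carbons C2' and C5', the O7 prenyl group inverts to the 1,1-dimethylallyl group and should prefer C6 over C8 because the new quaternary carbon avoids the site between O1 and O7 and a meta alkoxy group directs migration away from itself, and Ac2O caps every phenol as it appears, which blocks the abnormal Claisen pathway, dihydrofuran formation and quinone methide opening of ring C, so C2 is not touched.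

Step 7
Reactants: 14 (2S)-2-(3,4-diacetoxy-2,5-diallylphenyl)-6-(2-methylbut-3-en-2-yl)chroman-7-yl acetate; 15 2-methylbut-2-ene
Product: 16 (2S)-2-[3,4-diacetoxy-2,5-bis(3-methylbut-2-enyl)phenyl]-6-(2-methylbut-3-en-2-yl)chroman-7-yl acetate
Conditions: 15 (large excess, co-solvent), second-generation Grubbs catalyst RuCl2(=CHPh)(PCy3)(H2IMes) (5 mol %), 1,4-benzoquinone (10 mol %), CH2Cl2, 40 °C, stopped when both allyl groups are consumed
Reagents that add atoms: none
Why: Olefin cross-metathesis of allyl arenes with 2-methylbut-2-ene (the standard allyl-to-prenyl conversion), in which the vinyl group of the 1,1-dimethylallyl unit is shielded by its quaternary allylic carbon and reacts much more slowly, while the acetates keep the catechol from binding ruthenium.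

Step 8
Reactants: 16 (2S)-2-[3,4-diacetoxy-2,5-bis(3-methylbut-2-enyl)phenyl]-6-(2-methylbut-3-en-2-yl)chroman-7-yl acetate
Product: 17 (2S)-2-[3,4-dihydroxy-2,5-bis(3-methylbut-2-enyl)phenyl]-6-(2-methylbut-3-en-2-yl)chroman-7-ol (CNP0118330.1)
Conditions: K2CO3 (catalytic), degassed MeOH, 0 °C; pH 6 phosphate buffer
Reagents that add atoms: none
Why: Base-catalysed transesterification of aryl acetates with methanol, run cold, briefly and without air so that the catechol is not oxidised and the 4'-phenoxide has no chance to open ring C through a quinone methide, which leaves C2 as set in step 4.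

Compound list
1 | resorcinol | Oc1cccc(O)c1 | starting material
2 | prenyl bromide (1-bromo-3-methylbut-2-ene) | CC(C)=CCBr | starting material
3 | 3-(3-methylbut-2-enyloxy)phenol | CC(C)=CCOc1cccc(O)c1 | intermediate
4 | 3,4-dihydroxybenzaldehyde | O=Cc1ccc(O)c(O)c1 | starting material
5 | allyl bromide | C=CCBr | starting material
6 | 3,4-bis(allyloxy)benzaldehyde | C=CCOc1ccc(C=O)cc1OCC=C | intermediate
7 | [3,4-bis(allyloxy)phenyl](chloro)methyl pivalate (racemic, not isolated) | CC(C)(C)C(=O)OC(Cl)c1ccc(OCC=C)c(OCC=C)c1 | intermediate
8 | [3,4-bis(allyloxy)phenyl][3-(3-methylbut-2-enyloxy)phenoxy]methyl pivalate (racemic) | CC(C)(C)C(=O)OC(Oc1cccc(OCC=C(C)C)c1)c1ccc(OCC=C)c(OCC=C)c1 | intermediate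
9 | tert-butyldimethyl(vinyloxy)silane | C=CO[Si](C)(C)C(C)(C)C | starting material
10 | aryl oxocarbenium ion (counter-ion: chiral imidodiphosphorimidate; not isolated) | CC(C)=CCOc1cccc([O+]=Cc2ccc(OCC=C)c(OCC=C)c2)c1 | intermediate
11 | (S)-configured open-chain silyloxocarbenium ion (not isolated) | CC(C)=CCOc1cccc(O[C@@H](CC=[O+][Si](C)(C)C(C)(C)C)c2ccc(OCC=C)c(OCC=C)c2)c1 | intermediate
12 | (2S,4S)-2-[3,4-bis(allyloxy)phenyl]-4-(tert-butyldimethylsilyloxy)-7-(3-methylbut-2-enyloxy)chroman | CC(C)=CCOc1ccc2c(c1)O[C@H](c1ccc(OCC=C)c(OCC=C)c1)C[C@@H]2O[Si](C)(C)C(C)(C)C | intermediate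
13 | (2S)-2-[3,4-bis(allyloxy)phenyl]-7-(3-methylbut-2-enyloxy)chroman | CC(C)=CCOc1ccc2c(c1)O[C@H](c1ccc(OCC=C)c(OCC=C)c1)CC2 | intermediate
14 | (2S)-2-(3,4-diacetoxy-2,5-diallylphenyl)-6-(2-methylbut-3-en-2-yl)chroman-7-yl acetate | C=CC(C)(C)c1cc2c(cc1OC(C)=O)O[C@H](c1cc(CC=C)c(OC(C)=O)c(OC(C)=O)c1CC=C)CC2 | intermediate
15 | 2-methylbut-2-ene | CC=C(C)C | starting material
16 | (2S)-2-[3,4-diacetoxy-2,5-bis(3-methylbut-2-enyl)phenyl]-6-(2-methylbut-3-en-2-yl)chroman-7-yl acetate | C=CC(C)(C)c1cc2c(cc1OC(C)=O)O[C@H](c1cc(CC=C(C)C)c(OC(C)=O)c(OC(C)=O)c1CC=C(C)C)CC2 | intermediate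
17 | (2S)-2-[3,4-dihydroxy-2,5-bis(3-methylbut-2-enyl)phenyl]-6-(2-methylbut-3-en-2-yl)chroman-7-ol (CNP0118330.1) | C=CC(C)(C)c1cc2c(cc1O)O[C@H](c1cc(CC=C(C)C)c(O)c(O)c1CC=C(C)C)CC2 | target

Total step count: 8. Longest linear sequence: 7 steps (4 → 6 → 8 → 12 → 13 → 14 → 16 → 17).

Steps most likely to fail

Step 4. The ion pair may discriminate poorly between the two faces of the cation. Turnover may stall. The open-chain aldehyde may also be released too early and lose the phenol by β-elimination. The fallback gives up catalyst control and resolves through the C4 oxygen; it sets out from 8 and 9 and comes back at 13.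
- The annulation is run with Me3SiOTf (20 mol %, CH2Cl2, −78 °C). This is the silyl triflate-catalysed addition of an enol silane to an acetal-type electrophile followed by Friedel–Crafts closure, i.e. the known racemic oxa-Povarov manifold. It gives the racemic 2,4-cis silyl ether F1.
- Bu4NF/AcOH in THF frees the racemic cis-flavan-4-ol F2.
- Lipase-catalysed kinetic resolution (Candida antarctica lipase B, vinyl acetate, MTBE, 30 °C) is an established way to resolve cis-flavan-4-ols.
- By the empirical rule for lipase acylation of secondary alcohols, it should leave the (2S,4S)-flavan-4-ol F3 untouched while the 4R enantiomer becomes the (2R,4R)-acetate F4. The cis relationship ties C2 to C4, so resolving C4 also resolves C2.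
- F3 is separated and reduced with Et3SiH/CF3CO2H (CH2Cl2, −40 °C) to 13.

Step 6. The prenyl group may migrate to C8 in competition with C6, or the 1,1-dimethylallyl group may isomerise before the phenol is capped. The fallback uses a removable blocking group at C8; it sets out from 2 (with 7 and 9 used as before) and comes back at 14.
- Purchased 2-bromobenzene-1,3-diol F5 is mono-alkylated with 2 (K2CO3, acetone) to 2-bromo-3-(3-methylbut-2-enyloxy)phenol F6.
- Chloro ester 7 under the conditions of step 3 gives the bromo acylal F7.
- The conditions of step 4 give the (2S,4S)-8-bromo silyl ether F8. The bromine also closes the site between the two oxygens to the Friedel–Crafts closure.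
- The conditions of step 5 give the (2S)-8-bromo tri-ether F9.
- Rearrangement and acetylation as in step 6, now with C6 as the only free ortho carbon of O7, give the 8-bromo triacetate F10.
- Radical hydrodebromination (Bu3SnH, AIBN, toluene, 80 °C) leads to 14. The C8 radical points away from C2–H, so the stereocentre is out of its reach.

Step 3. The acyl chloride addition may revert for the electron-rich aldehyde, the acyl group may transfer to the phenoxide, or 8 may hydrolyse during isolation. The fallback changes the nucleofuge to benzotriazole; it sets out from 6 and 3 and comes back at 12.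
- Compound 6, 1H-benzotriazole and SOCl2 (CH2Cl2, reflux) give 1-{[3,4-bis(allyloxy)phenyl](chloro)methyl}benzotriazole F11.
- The sodium salt of 3 (NaH, THF/DMF, 0 °C) displaces chloride to give the chromatography-stable aryloxy(aryl)methylbenzotriazole F12.
- F12 takes the place of 8 in step 4. Benzotriazole is a very weak base and a better nucleofuge than the aryloxide, so it leaves on protonation and the same cation 10 is reached.

Further compounds
F1 | step 4 | racemic 2,4-cis-2-[3,4-bis(allyloxy)phenyl]-4-(tert-butyldimethylsilyloxy)-7-(3-methylbut-2-enyloxy)chroman | CC(C)=CCOc1ccc2c(c1)OC(c1ccc(OCC=C)c(OCC=C)c1)CC2O[Si](C)(C)C(C)(C)C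
F2 | step 4 | racemic 2,4-cis-2-[3,4-bis(allyloxy)phenyl]-7-(3-methylbut-2-enyloxy)chroman-4-ol | CC(C)=CCOc1ccc2c(c1)OC(c1ccc(OCC=C)c(OCC=C)c1)CC2O
F3 | step 4 | (2S,4S)-2-[3,4-bis(allyloxy)phenyl]-7-(3-methylbut-2-enyloxy)chroman-4-ol | CC(C)=CCOc1ccc2c(c1)O[C@H](c1ccc(OCC=C)c(OCC=C)c1)C[C@@H]2O
F4 | step 4 | (2R,4R)-2-[3,4-bis(allyloxy)phenyl]-7-(3-methylbut-2-enyloxy)chroman-4-yl acetate | CC(C)=CCOc1ccc2c(c1)O[C@@H](c1ccc(OCC=C)c(OCC=C)c1)C[C@H]2OC(C)=O
F5 | step 6 | 2-bromobenzene-1,3-diol (purchased) | Oc1cccc(O)c1Br
F6 | step 6 | 2-bromo-3-(3-methylbut-2-enyloxy)phenol | CC(C)=CCOc1cccc(O)c1Br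
F7 | step 6 | [3,4-bis(allyloxy)phenyl][2-bromo-3-(3-methylbut-2-enyloxy)phenoxy]methyl pivalate (racemic) | CC(C)(C)C(=O)OC(Oc1cccc(OCC=C(C)C)c1Br)c1ccc(OCC=C)c(OCC=C)c1
F8 | step 6 | (2S,4S)-2-[3,4-bis(allyloxy)phenyl]-8-bromo-4-(tert-butyldimethylsilyloxy)-7-(3-methylbut-2-enyloxy)chroman | CC(C)=CCOc1ccc2c(c1Br)O[C@H](c1ccc(OCC=C)c(OCC=C)c1)C[C@@H]2O[Si](C)(C)C(C)(C)C
F9 | step 6 | (2S)-2-[3,4-bis(allyloxy)phenyl]-8-bromo-7-(3-methylbut-2-enyloxy)chroman | CC(C)=CCOc1ccc2c(c1Br)O[C@H](c1ccc(OCC=C)c(OCC=C)c1)CC2
F10 | step 6 | (2S)-8-bromo-2-(3,4-diacetoxy-2,5-diallylphenyl)-6-(2-methylbut-3-en-2-yl)chroman-7-yl acetate | C=CC(C)(C)c1cc2c(c(Br)c1OC(C)=O)O[C@H](c1cc(CC=C)c(OC(C)=O)c(OC(C)=O)c1CC=C)CC2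
F11 | step 3 | 1-{[3,4-bis(allyloxy)phenyl](chloro)methyl}-1H-benzotriazole (racemic) | ClC(c1ccc(OCC=C)c(OCC=C)c1)n1nnc2ccccc12
F12 | step 3 | 1-{[3,4-bis(allyloxy)phenyl][3-(3-methylbut-2-enyloxy)phenoxy]methyl}-1H-benzotriazole (racemic) | CC(C)=CCOc1cccc(OC(c2ccc(OCC=C)c(OCC=C)c2)n2nnc3ccccc23)c1
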